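**Retrosynthetic overview**

1. Numbering: ring O1, C2 (S, bears the acrylic unit), C3, C4=C5, C6; side chain C1'–C13' counted from C5. Acid 26 comes from silyl ether 23 by desilylation and two oxidations; the acrylic acid is carried as its allylic CH2OSi form, so no radical acceptor exists before the end.
2. Key disconnection C6'–C7': nickel-electrocatalysed decarboxylative alkenylation of the N-hydroxyphthalimide ester 18 (C6' radical precursor) with the (E)-alkenyl iodide 22 (C7'–C13').
3. Enabling feature: the chain is a skipped 1,5-polyene. C6' is a primary sp3 carbon homoallylic to C3'=C4', so a carboxyl on it is the direct product of a Johnson–Claisen rearrangement and its radical has no productive cyclisation. C7' is the unsubstituted sp2 end of the E-trisubstituted C7'=C8' alkene, so it can be an alkenyl iodide from alkyne carboalumination. Ring O1/C2–C6 is remote (C2 is nine bonds from C6').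
4. 18 ⇐ Johnson–Claisen (sets E-C3'=C4') of isopropenyl carbinol 14 ⇐ aldehyde 13 ⇐ ring allylic chloride 8 + lithiated acetaldehyde imine 11.
5. Ring order: the single ring (dihydropyran) is closed first, by ring-closing metathesis (C4=C5) of ether 7, made from dichloride 6 and homoallylic alcohol 5; the C2 centre of 5 comes from asymmetric allylboration of enal 3.

Key step: step 14

Remark: (−)-Ipc2B(allyl) (pentane solution), CH2=C(CH3)MgBr (THF solution) and LiC≡CH·H2NCH2CH2NH2 are taken as purchased reagents; imine 11 is made in step 6. Names written as "5,6-dihydro-2H-pyran-3-yl" use substituent numbering; their (6S) centre is the same carbon as C2 of the target.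

**Step 1**
Reactants: 1 2-methylidenepropane-1,3-diol
Product: 2 2-{[(tert-butyldiphenylsilyl)oxy]methyl}prop-2-en-1-ol
Conditions: NaH (1.0 equiv), THF, 0 °C to rt; then t-BuPh2SiCl (1.0 equiv)
Reagents that add atoms: tert-butyl(chloro)diphenylsilane, CC(C)(C)[Si](Cl)(c1ccccc1)c1ccccc1
Why: Silyl ether formation on the monosodium alkoxide of the symmetrical diol should stop after one silylation and give the mono-protected diol.

**Step 2**
Reactants: 2 2-{[(tert-butyldiphenylsilyl)oxy]methyl}prop-2-en-1-ol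
Product: 3 2-{[(tert-butyldiphenylsilyl)oxy]methyl}prop-2-enal
Conditions: MnO2 (excess), CH2Cl2, rt
Reagents that add atoms: none
Why: MnO2 allylic oxidation should convert the primary allylic alcohol into the 2-substituted acrolein without over-oxidation.

**Step 3**
Reactants: 3 2-{[(tert-butyldiphenylsilyl)oxy]methyl}prop-2-enal
Product: 5 (3S)-2-{[(tert-butyldiphenylsilyl)oxy]methyl}hexa-1,5-dien-3-ol, via borinate ester 4 (not isolated)
Conditions: (−)-Ipc2B(allyl) (1 M in pentane), Et2O, −78 °C; then NaOH, H2O2, 0 °C to rt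
Reagents that add atoms: (−)-B-allyldiisopinocampheylborane, C=CCB([C@H]1[C@H](C)[C@H]2C[C@@H](C1)C2(C)C)[C@H]1[C@H](C)[C@H]2C[C@@H](C1)C2(C)C
Why: Brown allylboration through a closed chair-like six-membered transition state should give only 1,2-addition, and the isopinocampheyl groups derived from (+)-α-pinene direct the allyl group to the Si face of the aldehyde, which sets the carbinol centre (the later ring C2) as S.

**Step 4**
Reactants: 5 (3S)-2-{[(tert-butyldiphenylsilyl)oxy]methyl}hexa-1,5-dien-3-ol; 6 3-chloro-2-(chloromethyl)prop-1-ene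
Product: 7 tert-butyl{[(3S)-3-{[2-(chloromethyl)prop-2-en-1-yl]oxy}-2-methylidenehex-5-en-1-yl]oxy}diphenylsilane
Conditions: NaH, Bu4NI (cat.), THF, 0 °C to rt; 6 (5 equiv)
Reagents that add atoms: none
Why: Williamson etherification should be clean because SN2 and SN2' attack on the symmetrical dichloride give the same ether, the excess of 6 suppresses double substitution, and THF without DMF disfavours silyl migration; the C–O bond at the stereocentre is not broken.

**Step 5**
Reactants: 7 tert-butyl{[(3S)-3-{[2-(chloromethyl)prop-2-en-1-yl]oxy}-2-methylidenehex-5-en-1-yl]oxy}diphenylsilane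
Product: 8 tert-butyl({2-[(2S)-5-(chloromethyl)-3,6-dihydro-2H-pyran-2-yl]prop-2-en-1-yl}oxy)diphenylsilane
Conditions: second-generation Grubbs catalyst (5 mol%), CH2Cl2 (0.01 M), 40 °C
Reagents that add atoms: none
Why: Ring-closing metathesis should start at the monosubstituted allyl alkene and close onto the 1,1-disubstituted ether alkene to give the six-membered ring with the trisubstituted C4=C5 bond, since closure onto the other 1,1-disubstituted alkene would need a cyclobutene or a tetrasubstituted dihydrofuran.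

**Step 6**
Reactants: 9 acetaldehyde; 10 tert-butylamine
Product: 11 (E)-N-tert-butylethanimine
Conditions: neat, 0 °C; then KOH pellets, distillation
Reagents that add atoms: none
Why: Imine condensation of an unhindered aldehyde with a primary amine should be complete once water is taken up by KOH.

**Step 7**
Reactants: 8 tert-butyl({2-[(2S)-5-(chloromethyl)-3,6-dihydro-2H-pyran-2-yl]prop-2-en-1-yl}oxy)diphenylsilane; 11 (E)-N-tert-butylethanimine
Product: 13 3-[(6S)-6-(3-{[tert-butyl(diphenyl)silyl]oxy}prop-1-en-2-yl)-5,6-dihydro-2H-pyran-3-yl]propanal, via alkylated imine 12 (not isolated)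
Conditions: 11, LiN(iPr)2, THF, 0 °C; then 8, −78 to 0 °C; then aq. oxalic acid, rt
Reagents that add atoms: water, O
Why: Stork metalloenamine alkylation should work because the lithiated imine is a soft carbon nucleophile that displaces the unhindered primary allylic chloride by SN2, and mild acid hydrolysis then releases the aldehyde with C1'–C3' in place.

**Step 8**
Reactants: 13 3-[(6S)-6-(3-{[tert-butyl(diphenyl)silyl]oxy}prop-1-en-2-yl)-5,6-dihydro-2H-pyran-3-yl]propanal
Product: 14 5-[(6S)-6-(3-{[tert-butyl(diphenyl)silyl]oxy}prop-1-en-2-yl)-5,6-dihydro-2H-pyran-3-yl]-2-methylpent-1-en-3-ol (both carbinol epimers)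
Conditions: CH2=C(CH3)MgBr, THF, −78 to 0 °C; aq. NH4Cl
Reagents that add atoms: isopropenylmagnesium bromide, C=C(C)[Mg]Br
Why: Grignard 1,2-addition to the aldehyde should give the isopropenyl carbinol; the new carbinol centre is uncontrolled, which does not matter because step 9 destroys it.

**Step 9**
Reactants: 14 5-[(6S)-6-(3-{[tert-butyl(diphenyl)silyl]oxy}prop-1-en-2-yl)-5,6-dihydro-2H-pyran-3-yl]-2-methylpent-1-en-3-ol
Product: 16 ethyl (4E)-7-[(6S)-6-(3-{[tert-butyl(diphenyl)silyl]oxy}prop-1-en-2-yl)-5,6-dihydro-2H-pyran-3-yl]-4-methylhept-4-enoate, via ketene acetal 15 (not isolated)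
Conditions: CH3C(OEt)3 (8 equiv), EtCO2H (cat.), 138 °C, EtOH distilled off
Reagents that add atoms: triethyl orthoacetate, CC(OCC)(OCC)OCC
Why: Johnson–Claisen rearrangement through a chair transition state with the C2' chain pseudo-equatorial should convert both carbinol epimers into the E-configured C3'=C4' alkene and add C5', C6' and the carboxyl carbon.

**Step 10**
Reactants: 16 ethyl (4E)-7-[(6S)-6-(3-{[tert-butyl(diphenyl)silyl]oxy}prop-1-en-2-yl)-5,6-dihydro-2H-pyran-3-yl]-4-methylhept-4-enoate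
Product: 17 (4E)-7-[(6S)-6-(3-{[tert-butyl(diphenyl)silyl]oxy}prop-1-en-2-yl)-5,6-dihydro-2H-pyran-3-yl]-4-methylhept-4-enoic acid
Conditions: LiOH·H2O, THF/MeOH/H2O, rt; then 1 M HCl to pH 3
Reagents that add atoms: lithium hydroxide, [Li+].[OH-]
Why: Saponification of the unhindered ethyl ester should proceed at room temperature, where the silyl ether and the alkenes are inert.

**Step 11**
Reactants: 17 (4E)-7-[(6S)-6-(3-{[tert-butyl(diphenyl)silyl]oxy}prop-1-en-2-yl)-5,6-dihydro-2H-pyran-3-yl]-4-methylhept-4-enoic acid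
Product: 18 1,3-dioxoisoindolin-2-yl (4E)-7-[(6S)-6-(3-{[tert-butyl(diphenyl)silyl]oxy}prop-1-en-2-yl)-5,6-dihydro-2H-pyran-3-yl]-4-methylhept-4-enoate
Conditions: N-hydroxyphthalimide, DIC, DMAP (cat.), CH2Cl2, rt
Reagents that add atoms: N-hydroxyphthalimide, O=C1c2ccccc2C(=O)N1O
Why: Carbodiimide (Steglich-type) esterification should give the redox-active ester of the primary acid under neutral conditions.

**Step 12**
Reactants: 19 5-bromo-2-methylpent-2-ene
Product: 20 6-methylhept-5-en-1-yne
Conditions: LiC≡CH·H2NCH2CH2NH2, DMSO, 15 °C to rt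
Reagents that add atoms: lithium acetylide–ethylenediamine complex, [Li+].[C-]#C.NCCN
Why: SN2 alkylation of the acetylide by the primary bromide in DMSO should give the terminal alkyne.

**Step 13**
Reactants: 20 6-methylhept-5-en-1-yne
Product: 22 (1E)-1-iodo-2,6-dimethylhepta-1,5-diene, via alkenylalane 21 (not isolated)
Conditions: AlMe3 (2 equiv), Cp2ZrCl2 (0.25 equiv), CH2Cl2, 0 °C to rt; then I2, THF, −30 to 0 °C
Reagents that add atoms: trimethylaluminium, C[Al](C)C; iodine, II
Why: Negishi carboalumination should add Me–Al syn across the terminal alkyne with methyl on the internal carbon, and iodinolysis of the C–Al bond with retention then fixes the E geometry of the later C7'=C8' alkene, while the trisubstituted alkene stays untouched.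

**Step 14**
Reactants: 18 1,3-dioxoisoindolin-2-yl (4E)-7-[(6S)-6-(3-{[tert-butyl(diphenyl)silyl]oxy}prop-1-en-2-yl)-5,6-dihydro-2H-pyran-3-yl]-4-methylhept-4-enoate; 22 (1E)-1-iodo-2,6-dimethylhepta-1,5-diene
Product: 23 tert-butyl({2-[(2S)-5-[(3E,7E)-4,8,12-trimethyltrideca-3,7,11-trien-1-yl]-3,6-dihydro-2H-pyran-2-yl]prop-2-en-1-yl}oxy)diphenylsilane
Conditions: NiCl2·6H2O (20 mol%), 2,2'-bipyridine (20 mol%), AgNO3 (0.3 equiv), DMF, undivided cell, Mg anode, reticulated vitreous carbon cathode, constant current, rt; 22 (2 equiv)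
Reagents that add atoms: none
Why: Cathodic reduction turns bipyridine-ligated divalent nickel into low-valent nickel, which adds oxidatively to the C–I bond of 22 with retention of the E geometry, while single-electron reduction of 18 (at the silver-coated cathode or by low-valent nickel) expels phthalimide anion and CO2 to give the primary homoallylic C6' radical; capture of this radical by the alkenylnickel species and reductive elimination from trivalent nickel form the C6'–C7' bond, with the Mg anode supplying the electrons. The closest known reaction type is the nickel-electrocatalytic decarboxylative alkenylation of redox-active esters with alkenyl halides used for modular assembly of polyene terpenoids, where N-hydroxyphthalimide esters of (E)-4-methylalk-4-enoic acids are joined to (E)-2-methylalk-1-enyl iodides. No ring is closed and no stereocentre is created; C2 is nine bonds from the radical site and is not touched. The selectivities needed are cross- over homo-coupling (excess 22, and the two partners are activated differently, one by oxidative addition and one by single-electron reduction), retention of both E alkenes (two-electron chemistry at C7', and at C6' the only radical cyclisation available is a reversible, degenerate 3-exo closure expected to be slower than capture by nickel) and the absence of radical acceptors, which is why the acrylic acid is held as an unactivated 1,1-disubstituted allylic silyl ether.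

**Step 15**
Reactants: 23 tert-butyl({2-[(2S)-5-[(3E,7E)-4,8,12-trimethyltrideca-3,7,11-trien-1-yl]-3,6-dihydro-2H-pyran-2-yl]prop-2-en-1-yl}oxy)diphenylsilane
Product: 24 2-[(2S)-5-[(3E,7E)-4,8,12-trimethyltrideca-3,7,11-trien-1-yl]-3,6-dihydro-2H-pyran-2-yl]prop-2-en-1-ol
Conditions: Bu4NF, THF, 0 °C to rt
Reagents that add atoms: none
Why: Fluoride-induced Si–O cleavage should release the primary allylic alcohol under conditions that leave the polyene and C2 untouched.

**Step 16**
Reactants: 24 2-[(2S)-5-[(3E,7E)-4,8,12-trimethyltrideca-3,7,11-trien-1-yl]-3,6-dihydro-2H-pyran-2-yl]prop-2-en-1-ol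
Product: 25 2-[(2S)-5-[(3E,7E)-4,8,12-trimethyltrideca-3,7,11-trien-1-yl]-3,6-dihydro-2H-pyran-2-yl]prop-2-enal
Conditions: MnO2 (excess), CH2Cl2, rt
Reagents that add atoms: none
Why: MnO2 allylic oxidation should be selective for the only allylic alcohol and, being neutral, should leave the isolated alkenes and the C2 centre unchanged.

**Step 17**
Reactants: 25 2-[(2S)-5-[(3E,7E)-4,8,12-trimethyltrideca-3,7,11-trien-1-yl]-3,6-dihydro-2H-pyran-2-yl]prop-2-enal
Product: 26 2-[(2S)-5-[(3E,7E)-4,8,12-trimethyltrideca-3,7,11-trien-1-yl]-3,6-dihydro-2H-pyran-2-yl]prop-2-enoic acid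
Conditions: NaClO2, NaH2PO4, 2-methylbut-2-ene (large excess), t-BuOH/H2O, 0 °C to rt
Reagents that add atoms: sodium chlorite, [Na+].[O-]Cl=O
Why: Pinnick oxidation should take the enal to the acrylic acid at pH 3–4, where C2 cannot epimerise and nothing adds to the acrylate, with 2-methylbut-2-ene scavenging the hypochlorous acid that would otherwise attack the chain alkenes.

**Compound list**

1 | 2-methylidenepropane-1,3-diol | C=C(CO)CO | starting material
2 | 2-{[(tert-butyldiphenylsilyl)oxy]methyl}prop-2-en-1-ol | C=C(CO)CO[Si](c1ccccc1)(c1ccccc1)C(C)(C)C | intermediate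
3 | 2-{[(tert-butyldiphenylsilyl)oxy]methyl}prop-2-enal | C=C(C=O)CO[Si](c1ccccc1)(c1ccccc1)C(C)(C)C | intermediate
4 | (3S)-2-{[(tert-butyldiphenylsilyl)oxy]methyl}hexa-1,5-dien-3-yl diisopinocampheylborinate | C=C(CO[Si](c1ccccc1)(c1ccccc1)C(C)(C)C)[C@H](CC=C)OB([C@H]1[C@H](C)[C@H]2C[C@@H](C1)C2(C)C)[C@H]1[C@H](C)[C@H]2C[C@@H](C1)C2(C)C | intermediate
5 | (3S)-2-{[(tert-butyldiphenylsilyl)oxy]methyl}hexa-1,5-dien-3-ol | C=C(CO[Si](c1ccccc1)(c1ccccc1)C(C)(C)C)[C@@H](O)CC=C | intermediate
6 | 3-chloro-2-(chloromethyl)prop-1-ene | C=C(CCl)CCl | starting material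
7 | tert-butyl{[(3S)-3-{[2-(chloromethyl)prop-2-en-1-yl]oxy}-2-methylidenehex-5-en-1-yl]oxy}diphenylsilane | C=C(CO[Si](c1ccccc1)(c1ccccc1)C(C)(C)C)[C@@H](OCC(=C)CCl)CC=C | intermediate
8 | tert-butyl({2-[(2S)-5-(chloromethyl)-3,6-dihydro-2H-pyran-2-yl]prop-2-en-1-yl}oxy)diphenylsilane | C=C(CO[Si](c1ccccc1)(c1ccccc1)C(C)(C)C)[C@@H]1CC=C(CCl)CO1 | intermediate
9 | acetaldehyde | CC=O | starting material
10 | tert-butylamine | CC(C)(C)N | starting material
11 | (E)-N-tert-butylethanimine | C/C=N/C(C)(C)C | intermediate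
12 | (E)-N-tert-butyl-3-[(6S)-6-(3-{[tert-butyl(diphenyl)silyl]oxy}prop-1-en-2-yl)-5,6-dihydro-2H-pyran-3-yl]propan-1-imine | C=C(CO[Si](c1ccccc1)(c1ccccc1)C(C)(C)C)[C@@H]1CC=C(CC/C=N/C(C)(C)C)CO1 | intermediate
13 | 3-[(6S)-6-(3-{[tert-butyl(diphenyl)silyl]oxy}prop-1-en-2-yl)-5,6-dihydro-2H-pyran-3-yl]propanal | C=C(CO[Si](c1ccccc1)(c1ccccc1)C(C)(C)C)[C@@H]1CC=C(CCC=O)CO1 | intermediate
14 | 5-[(6S)-6-(3-{[tert-butyl(diphenyl)silyl]oxy}prop-1-en-2-yl)-5,6-dihydro-2H-pyran-3-yl]-2-methylpent-1-en-3-ol (both carbinol epimers) | C=C(CO[Si](c1ccccc1)(c1ccccc1)C(C)(C)C)[C@@H]1CC=C(CCC(O)C(C)=C)CO1 | intermediate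
15 | 1-ethoxyethenyl ether (ketene acetal) of 14 | C=C(CO[Si](c1ccccc1)(c1ccccc1)C(C)(C)C)[C@@H]1CC=C(CCC(OC(=C)OCC)C(C)=C)CO1 | intermediate
16 | ethyl (4E)-7-[(6S)-6-(3-{[tert-butyl(diphenyl)silyl]oxy}prop-1-en-2-yl)-5,6-dihydro-2H-pyran-3-yl]-4-methylhept-4-enoate | C=C(CO[Si](c1ccccc1)(c1ccccc1)C(C)(C)C)[C@@H]1CC=C(CC/C=C(\C)CCC(=O)OCC)CO1 | intermediate
17 | (4E)-7-[(6S)-6-(3-{[tert-butyl(diphenyl)silyl]oxy}prop-1-en-2-yl)-5,6-dihydro-2H-pyran-3-yl]-4-methylhept-4-enoic acid | C=C(CO[Si](c1ccccc1)(c1ccccc1)C(C)(C)C)[C@@H]1CC=C(CC/C=C(\C)CCC(=O)O)CO1 | intermediate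
18 | 1,3-dioxoisoindolin-2-yl (4E)-7-[(6S)-6-(3-{[tert-butyl(diphenyl)silyl]oxy}prop-1-en-2-yl)-5,6-dihydro-2H-pyran-3-yl]-4-methylhept-4-enoate | C=C(CO[Si](c1ccccc1)(c1ccccc1)C(C)(C)C)[C@@H]1CC=C(CC/C=C(\C)CCC(=O)ON2C(=O)c3ccccc3C2=O)CO1 | intermediate
19 | 5-bromo-2-methylpent-2-ene | CC(C)=CCCBr | starting material
20 | 6-methylhept-5-en-1-yne | CC(C)=CCCC#C | intermediate
21 | [(1E)-2,6-dimethylhepta-1,5-dien-1-yl]dimethylalane | CC(C)=CCC/C(C)=C/[Al](C)C | intermediate
22 | (1E)-1-iodo-2,6-dimethylhepta-1,5-diene | CC(C)=CCC/C(C)=C/I | intermediate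
23 | tert-butyl({2-[(2S)-5-[(3E,7E)-4,8,12-trimethyltrideca-3,7,11-trien-1-yl]-3,6-dihydro-2H-pyran-2-yl]prop-2-en-1-yl}oxy)diphenylsilane | C=C(CO[Si](c1ccccc1)(c1ccccc1)C(C)(C)C)[C@@H]1CC=C(CC/C=C(\C)CC/C=C(\C)CCC=C(C)C)CO1 | intermediate
24 | 2-[(2S)-5-[(3E,7E)-4,8,12-trimethyltrideca-3,7,11-trien-1-yl]-3,6-dihydro-2H-pyran-2-yl]prop-2-en-1-ol | C=C(CO)[C@@H]1CC=C(CC/C=C(\C)CC/C=C(\C)CCC=C(C)C)CO1 | intermediate
25 | 2-[(2S)-5-[(3E,7E)-4,8,12-trimethyltrideca-3,7,11-trien-1-yl]-3,6-dihydro-2H-pyran-2-yl]prop-2-enal | C=C(C=O)[C@@H]1CC=C(CC/C=C(\C)CC/C=C(\C)CCC=C(C)C)CO1 | intermediate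
26 | 2-[(2S)-5-[(3E,7E)-4,8,12-trimethyltrideca-3,7,11-trien-1-yl]-3,6-dihydro-2H-pyran-2-yl]prop-2-enoic acid | C=C(C(=O)O)[C@@H]1CC=C(CC/C=C(\C)CC/C=C(\C)CCC=C(C)C)CO1 | target

**Step count and risks**

Total steps: 17. Longest linear sequence: 14 steps (steps 1–5, 7–11, 14–17).

Steps most likely to fail:

1. Step 14. The redox-active ester may be consumed unproductively (reduction to the alkane or loss of a β-hydrogen after decarboxylation), the iodide may homodimerise faster than cross-coupling, or the C3'=C4' geometry may erode through reversible 3-exo closure of the homoallylic radical. The fallback sets out from acid 17 and forms the same C6'–C7' bond by a two-electron Negishi coupling. Esterification of 17 with N-hydroxypyridine-2-thione (DCC, DMAP, CH2Cl2, dark) should give the Barton ester F1. Irradiation of F1 with iodoform should give, by radical iododecarboxylation, the primary homoallylic iodide F2. Zinc insertion (Zn dust, LiCl, THF) should give the alkylzinc iodide F3, and coupling of F3 with 22 under Pd(PPh3)4 catalysis comes back to the route at 23.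

2. Step 7. The lithiated imine may attack the ring alkene terminus with allylic transposition (SN2'), induce 1,4-elimination of HCl to a diene, or be alkylated twice. The fallback sets out from alcohol 5, brings C1'–C3' in before ring closure, and replaces steps 4, 5 and 7. CuI-catalysed carbomagnesiation of propargyl alcohol with commercial [2-(1,3-dioxan-2-yl)ethyl]magnesium bromide should give 2-[2-(1,3-dioxan-2-yl)ethyl]prop-2-en-1-ol F4. Appel bromination (CBr4, PPh3) should give 2-[3-(bromomethyl)but-3-en-1-yl]-1,3-dioxane F5. Williamson etherification of 5 with F5 (NaH, THF) should give the diene ether F6, ring-closing metathesis with the second-generation Grubbs catalyst should give the dioxane-protected dihydropyran F7, and acetal hydrolysis (aq. HCl, THF) comes back to the route at aldehyde 13.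

3. Step 9. At 138 °C with acid, the allylic alcohol or the doubly allylic ring ether may ionise or eliminate, or the silyl ether may be lost, before the rearrangement is complete. The fallback sets out from 14 and runs the rearrangement under basic, low-temperature conditions. Acetylation (Ac2O, pyridine, DMAP) should give the allylic acetate F8. Ireland–Claisen rearrangement (LiN(iPr)2, Me3SiCl, THF, −78 °C to rt) should pass through the trimethylsilyl ketene acetal F9 to the trimethylsilyl ester F10 with the same chair-controlled E selectivity. Dilute acid work-up comes back to the route at acid 17, so step 10 is then not needed.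

**Further compounds**

F1 | step 14 | 2-thioxopyridin-1(2H)-yl (4E)-7-[(6S)-6-(3-{[tert-butyl(diphenyl)silyl]oxy}prop-1-en-2-yl)-5,6-dihydro-2H-pyran-3-yl]-4-methylhept-4-enoate | C=C(CO[Si](c1ccccc1)(c1ccccc1)C(C)(C)C)[C@@H]1CC=C(CC/C=C(\C)CCC(=O)ON2C=CC=CC2=S)CO1
F2 | step 14 | tert-butyl({2-[(2S)-5-[(3E)-6-iodo-4-methylhex-3-en-1-yl]-3,6-dihydro-2H-pyran-2-yl]prop-2-en-1-yl}oxy)diphenylsilane | C=C(CO[Si](c1ccccc1)(c1ccccc1)C(C)(C)C)[C@@H]1CC=C(CC/C=C(\C)CCI)CO1
F3 | step 14 | {(3E)-6-[(6S)-6-(3-{[tert-butyl(diphenyl)silyl]oxy}prop-1-en-2-yl)-5,6-dihydro-2H-pyran-3-yl]-3-methylhex-3-en-1-yl}zinc iodide | C=C(CO[Si](c1ccccc1)(c1ccccc1)C(C)(C)C)[C@@H]1CC=C(CC/C=C(\C)CC[Zn]I)CO1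
F4 | step 7 | 2-[2-(1,3-dioxan-2-yl)ethyl]prop-2-en-1-ol | C=C(CO)CCC1OCCCO1
F5 | step 7 | 2-[3-(bromomethyl)but-3-en-1-yl]-1,3-dioxane | C=C(CBr)CCC1OCCCO1
F6 | step 7 | tert-butyl{[(3S)-3-({2-[2-(1,3-dioxan-2-yl)ethyl]prop-2-en-1-yl}oxy)-2-methylidenehex-5-en-1-yl]oxy}diphenylsilane | C=C(CO[Si](c1ccccc1)(c1ccccc1)C(C)(C)C)[C@@H](OCC(=C)CCC1OCCCO1)CC=C
F7 | step 7 | tert-butyl({2-[(2S)-5-[2-(1,3-dioxan-2-yl)ethyl]-3,6-dihydro-2H-pyran-2-yl]prop-2-en-1-yl}oxy)diphenylsilane | C=C(CO[Si](c1ccccc1)(c1ccccc1)C(C)(C)C)[C@@H]1CC=C(CCC2OCCCO2)CO1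
F8 | step 9 | 5-[(6S)-6-(3-{[tert-butyl(diphenyl)silyl]oxy}prop-1-en-2-yl)-5,6-dihydro-2H-pyran-3-yl]-2-methylpent-1-en-3-yl acetate | C=C(CO[Si](c1ccccc1)(c1ccccc1)C(C)(C)C)[C@@H]1CC=C(CCC(OC(C)=O)C(C)=C)CO1
F9 | step 9 | trimethylsilyl ketene acetal of F8 | C=C(CO[Si](c1ccccc1)(c1ccccc1)C(C)(C)C)[C@@H]1CC=C(CCC(OC(=C)O[Si](C)(C)C)C(C)=C)CO1
F10 | step 9 | trimethylsilyl (4E)-7-[(6S)-6-(3-{[tert-butyl(diphenyl)silyl]oxy}prop-1-en-2-yl)-5,6-dihydro-2H-pyran-3-yl]-4-methylhept-4-enoate | C=C(CO[Si](c1ccccc1)(c1ccccc1)C(C)(C)C)[C@@H]1CC=C(CC/C=C(\C)CCC(=O)O[Si](C)(C)C)CO1
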